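**Plan**

- Retrosynthetic cuts, in order: the two catechol O–benzyl bonds (protection only); the bond from the tetralone aromatic carbon C4a to the stereogenic carbon C4, which opens the ketone ring to an open-chain 4-hydroxy-4-naphthylbutyrophenone; the aryl–C(=O) bond (aryllithium plus γ-lactone); the C3–C4 bond of the chain (naphthaldehyde plus propanoate homoenolate); the naphthalene–CHO bond.
- Enabling feature: C4 sits on naphthalene C1, para to the free naphthalene C4–OH, so it is the methide carbon of a 1,4-naphthoquinone methide. The tetralone carbon C4a is para to the C7 oxygen of the catechol ring, so it is the one nucleophilic carbon that can reach C4 through a six-membered transition state.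
- Forward order: the naphthalene and the catechol ring are bought intact and the four-carbon chain is assembled between them. The only ring made is the six-membered ketone ring, closed late by the key step.
- Stereochemistry: the precursor carbinol is racemic and its configuration is erased in the planar quinone methide. The single stereocenter is set in the ring closure by a chiral Brønsted acid (chiral counter-anion control).

Key step: step 8

Assumption: the (R)-configured acid is taken to deliver the (S)-configured product; if a first cyclisation shows the opposite sense, the (S)-acid is used and nothing else changes.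

**Route**

Step 1
Reactants: 1 1,5-dimethoxynaphthalene
Product: 3 4,8-dimethoxynaphthalene-1-carbaldehyde, via iminium salt 2 (not isolated)
Conditions: POCl3, DMF, 0 to 90 °C; then aq. NaOAc
Reagents that add atoms: N,N-dimethylformamide CN(C)C=O; water O
Why: Vilsmeier–Haack formylation; each methoxy group directs to its para position and the two para positions are equivalent by symmetry, so one aldehyde should form, and the formyl group then deactivates the ring against a second attack.

Step 2
Reactants: 3 4,8-dimethoxynaphthalene-1-carbaldehyde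
Product: 4 4-hydroxy-8-methoxynaphthalene-1-carbaldehyde
Conditions: NaSEt, DMF, 100 °C; then aq. HCl
Reagents that add atoms: none
Why: Nucleophilic (SN2) O-demethylation by thiolate; the 4-methoxy group is para to the formyl group and leaves as a vinylogous carboxylate, whereas the 8-methoxy group on the other ring is not conjugated with the aldehyde, and the naphthoxide formed resists a second attack.

Step 3
Reactants: 4 4-hydroxy-8-methoxynaphthalene-1-carbaldehyde
Product: 5 8-methoxy-4-{[tri(propan-2-yl)silyl]oxy}naphthalene-1-carbaldehyde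
Conditions: i-Pr3SiCl, imidazole, DMF, rt
Reagents that add atoms: triisopropylsilyl chloride CC(C)[Si](Cl)(C(C)C)C(C)C
Why: Standard silylation of a phenol; the bulky silyl ether masks the acidic naphthol against the organometallic reagents of steps 4 and 6 and restores the electrophilicity of the aldehyde.

Step 4
Reactants: 5 8-methoxy-4-{[tri(propan-2-yl)silyl]oxy}naphthalene-1-carbaldehyde; 6 ethyl 3-iodopropanoate
Product: 10 racemic 5-(8-methoxy-4-{[tri(propan-2-yl)silyl]oxy}naphthalen-1-yl)oxolan-2-one, via zinc homoenolate 7 (not isolated), via titanium homoenolate 8 (not isolated), via hydroxy ester 9 (not isolated)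
Conditions: 6, Zn dust (Me3SiCl-activated), THF, 35 °C; ClTi(OiPr)3, CH2Cl2, −20 °C; then 5, −20 °C to rt, then 40 °C; aq. NH4Cl
Reagents that add atoms: none
Why: Ester homoenolate addition to an aldehyde (zinc insertion, transmetalation to titanium, carbonyl addition) followed by lactonisation of the titanium alkoxide; the mild triisopropoxytitanium reagent should spare the acid-labile electron-rich benzylic alkoxide, and the new carbinol centre needs no control because it is erased in step 8.

Step 5
Reactants: 11 3-bromobenzene-1,2-diol
Product: 12 1,2-bis(benzyloxy)-3-bromobenzene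
Conditions: BnBr, K2CO3, DMF, 60 °C
Reagents that add atoms: benzyl bromide BrCc1ccccc1
Why: Williamson etherification of both phenols; benzyl ethers survive the aryllithium chemistry and the acid of step 8 and come off by hydrogenolysis without touching the methyl ether.

Step 6
Reactants: 12 1,2-bis(benzyloxy)-3-bromobenzene; 10 racemic 5-(8-methoxy-4-{[tri(propan-2-yl)silyl]oxy}naphthalen-1-yl)oxolan-2-one
Product: 14 racemic 1-[2,3-bis(benzyloxy)phenyl]-4-hydroxy-4-(8-methoxy-4-{[tri(propan-2-yl)silyl]oxy}naphthalen-1-yl)butan-1-one, via aryllithium 13 (not isolated)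
Conditions: 12, n-BuLi, THF, −78 °C; then 10, −78 °C; aq. NH4Cl
Reagents that add atoms: none
Why: Bromine–lithium exchange followed by acyl substitution on the γ-lactone; the lithium lactolate is stable at −78 °C and the ketone released on work-up is ortho-substituted, so single addition to the γ-hydroxy ketone should prevail.

Step 7
Reactants: 14 racemic 1-[2,3-bis(benzyloxy)phenyl]-4-hydroxy-4-(8-methoxy-4-{[tri(propan-2-yl)silyl]oxy}naphthalen-1-yl)butan-1-one
Product: 15 racemic 1-[2,3-bis(benzyloxy)phenyl]-4-hydroxy-4-(4-hydroxy-8-methoxynaphthalen-1-yl)butan-1-one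
Conditions: Bu4NF, AcOH (1 equiv per fluoride), THF, 0 °C
Reagents that add atoms: none
Why: Fluoride cleavage of an aryl silyl ether; the acetic acid buffer keeps the medium near neutral so that the p-hydroxy-benzylic carbinol is not ionised before the chiral acid is present.

Step 8
Reactants: 15 racemic 1-[2,3-bis(benzyloxy)phenyl]-4-hydroxy-4-(4-hydroxy-8-methoxynaphthalen-1-yl)butan-1-one
Product: 17 (4S)-7,8-bis(benzyloxy)-4-(4-hydroxy-8-methoxynaphthalen-1-yl)-3,4-dihydronaphthalen-1(2H)-one, via naphthoquinone methide 16 (not isolated)
Conditions: (R)-3,3'-bis(2,4,6-triisopropylphenyl)-1,1'-binaphthalene-2,2'-diyl N-triflylphosphoramide (10 mol%), 5 Å molecular sieves, CH2Cl2 (0.005 M), −40 to 0 °C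
Reagents that add atoms: none
Why: Proposed new method: the chiral N-triflylphosphoramide should ionise the p-hydroxy-naphthylic carbinol of 15 with loss of water to the 1,4-naphthoquinone methide 16, which stays hydrogen-bonded to or protonated by the chiral anion, and the bis(benzyloxy)aryl ketone ring then adds through its carbon para to the 3-benzyloxy group to the methide carbon in a Friedel–Crafts 1,6-addition, after which both rings rearomatise. The closest known reaction types are the chiral phosphoric acid-catalysed intermolecular 1,6-addition of phenols, naphthols and indoles to para-quinone methides generated in situ from p-hydroxybenzyl alcohols, and the Lewis acid-mediated closure of benzylic cations onto alkoxy-substituted aroyl rings that gives racemic 4-aryl-1-tetralones; the intramolecular, enantioselective combination on a naphthoquinone methide has not been shown. The one new ring, the six-membered ketone ring, closes in a 6-exo-trig mode onto the exocyclic methide C=C. The one new stereocenter, the diarylmethine carbon, is set under catalyst control, the bound chiral phosphoramide anion shielding one face of the planar methide. The step needs C-alkylation at the aryl carbon ortho to the acyl group in preference to intermolecular attack by a naphthol ring of a second molecule and to O-closure through the ketone. The 3-benzyloxy group activates exactly this carbon, the 2-benzyl ether rules out phenol O-alkylation, high dilution disfavours the bimolecular path, and both the dihydrofuran from ketone O-attack and the alkenylnaphthol tautomer of 16 should reopen under the acid and drain into the irreversible C–C closure.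

Step 9
Reactants: 17 (4S)-7,8-bis(benzyloxy)-4-(4-hydroxy-8-methoxynaphthalen-1-yl)-3,4-dihydronaphthalen-1(2H)-one
Product: 18 (4S)-7,8-dihydroxy-4-(4-hydroxy-8-methoxynaphthalen-1-yl)-3,4-dihydronaphthalen-1(2H)-one
Conditions: H2 (1 atm), 10% Pd/C, EtOAc–MeOH, rt
Reagents that add atoms: none
Why: Hydrogenolysis of aryl benzyl ethers under neutral conditions; the diarylmethine carbon carries no leaving group and the aryl ketone is not reduced at ambient pressure without acid, so the stereocenter and the ketone should persist.

**Compound list**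

1 | 1,5-dimethoxynaphthalene | COc1cccc2c(OC)cccc12 | starting material
2 | N-[(4,8-dimethoxynaphthalen-1-yl)methylidene]-N-methylmethanaminium chloride (formed in the flask) | COc1cccc2c(OC)ccc(C=[N+](C)C)c12.[Cl-] | intermediate
3 | 4,8-dimethoxynaphthalene-1-carbaldehyde | COc1cccc2c(OC)ccc(C=O)c12 | intermediate
4 | 4-hydroxy-8-methoxynaphthalene-1-carbaldehyde | COc1cccc2c(O)ccc(C=O)c12 | intermediate
5 | 8-methoxy-4-{[tri(propan-2-yl)silyl]oxy}naphthalene-1-carbaldehyde | COc1cccc2c(O[Si](C(C)C)(C(C)C)C(C)C)ccc(C=O)c12 | intermediate
6 | ethyl 3-iodopropanoate | CCOC(=O)CCI | starting material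
7 | (3-ethoxy-3-oxopropyl)zinc iodide (formed in the flask) | CCOC(=O)CC[Zn]I | intermediate
8 | (3-ethoxy-3-oxopropyl)tri(propan-2-yloxy)titanium (formed in the flask) | CCOC(=O)CC[Ti](OC(C)C)(OC(C)C)OC(C)C | intermediate
9 | racemic ethyl 4-hydroxy-4-(8-methoxy-4-{[tri(propan-2-yl)silyl]oxy}naphthalen-1-yl)butanoate (present as its titanium alkoxide in the flask) | CCOC(=O)CCC(O)c1ccc(O[Si](C(C)C)(C(C)C)C(C)C)c2cccc(OC)c12 | intermediate
10 | racemic 5-(8-methoxy-4-{[tri(propan-2-yl)silyl]oxy}naphthalen-1-yl)oxolan-2-one | O=C1CCC(O1)c1ccc(O[Si](C(C)C)(C(C)C)C(C)C)c2cccc(OC)c12 | intermediate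
11 | 3-bromobenzene-1,2-diol | Oc1cccc(Br)c1O | starting material
12 | 1,2-bis(benzyloxy)-3-bromobenzene | Brc1cccc(OCc2ccccc2)c1OCc1ccccc1 | intermediate
13 | [2,3-bis(benzyloxy)phenyl]lithium (formed in the flask) | [Li]c1cccc(OCc2ccccc2)c1OCc1ccccc1 | intermediate
14 | racemic 1-[2,3-bis(benzyloxy)phenyl]-4-hydroxy-4-(8-methoxy-4-{[tri(propan-2-yl)silyl]oxy}naphthalen-1-yl)butan-1-one | O=C(CCC(O)c1ccc(O[Si](C(C)C)(C(C)C)C(C)C)c2cccc(OC)c12)c1cccc(OCc2ccccc2)c1OCc1ccccc1 | intermediate
15 | racemic 1-[2,3-bis(benzyloxy)phenyl]-4-hydroxy-4-(4-hydroxy-8-methoxynaphthalen-1-yl)butan-1-one | O=C(CCC(O)c1ccc(O)c2cccc(OC)c12)c1cccc(OCc2ccccc2)c1OCc1ccccc1 | intermediate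
16 | 4-{4-[2,3-bis(benzyloxy)phenyl]-4-oxobutylidene}-5-methoxynaphthalen-1(4H)-one (formed in the flask, alkene geometry not defined) | O=C(CCC=C1C=CC(=O)c2cccc(OC)c12)c1cccc(OCc2ccccc2)c1OCc1ccccc1 | intermediate
17 | (4S)-7,8-bis(benzyloxy)-4-(4-hydroxy-8-methoxynaphthalen-1-yl)-3,4-dihydronaphthalen-1(2H)-one | COc1cccc2c(O)ccc([C@@H]3CCC(=O)c4c3ccc(OCc5ccccc5)c4OCc6ccccc6)c12 | intermediate
18 | (4S)-7,8-dihydroxy-4-(4-hydroxy-8-methoxynaphthalen-1-yl)-3,4-dihydronaphthalen-1(2H)-one | COc1cccc2c(O)ccc([C@@H]3CCC(=O)c4c3ccc(O)c4O)c12 | target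

**Count**

Total steps: 9. Longest linear sequence: 8 (steps 1, 2, 3, 4, 6, 7, 8, 9); step 5 is a one-step side branch.

**Steps most likely to fail**

Step 8. Facial discrimination in the ion pair may be weak, and because the acyl group lowers the nucleophilicity of the attacking ring, bimolecular alkylation of a free naphthol ring may run ahead of ring closure. The fallback uses known chemistry, sets out from 14 and comes back at 17. The ring is closed while the naphthol is still silylated, so no free naphthol nucleophile is present: BF3·OEt2, CH2Cl2, −40 to 0 °C, a classical Friedel–Crafts cyclodehydration of an electron-rich benzylic alcohol onto a tethered alkoxyarene. This should give racemic 7,8-bis(benzyloxy)-4-(8-methoxy-4-{[tri(propan-2-yl)silyl]oxy}naphthalen-1-yl)-3,4-dihydronaphthalen-1(2H)-one F1. Bu4NF/AcOH in THF then frees racemic 7,8-bis(benzyloxy)-4-(4-hydroxy-8-methoxynaphthalen-1-yl)-3,4-dihydronaphthalen-1(2H)-one F2. Preparative HPLC on an amylose tris(3,5-dimethylphenylcarbamate) stationary phase separates 17 from its antipode, (4R)-7,8-bis(benzyloxy)-4-(4-hydroxy-8-methoxynaphthalen-1-yl)-3,4-dihydronaphthalen-1(2H)-one F3. The configuration is then fixed by resolution instead of catalysis.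

Step 2. The thiolate may attack the wrong methyl ether or both. The fallback sets out from 1 and comes back at 5; it differentiates the two oxygens before the carbon substituent is introduced and lets the free hydroxyl direct. Mono-demethylation of 1 with NaSEt in DMF should stop at 5-methoxynaphthalen-1-ol F4, because the naphthoxide resists a second attack. Para-bromination with NBS in MeCN at −20 °C should give 4-bromo-5-methoxynaphthalen-1-ol F5. Silylation (i-Pr3SiCl, imidazole) gives [(4-bromo-5-methoxynaphthalen-1-yl)oxy]tri(propan-2-yl)silane F6. Bromine–lithium exchange with n-BuLi in THF at −78 °C gives (8-methoxy-4-{[tri(propan-2-yl)silyl]oxy}naphthalen-1-yl)lithium F7, which is quenched with DMF to give 5.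

Step 4. The soft homoenolate may add sluggishly to the peri-hindered, electron-rich aldehyde, and lactonisation may stay incomplete. The fallback sets out from 5 and comes back at 10; it uses a hard Grignard reagent and adjusts the oxidation level afterwards. The reagent chloromagnesium 3-(chloromagnesio)propan-1-olate F8 (from 3-chloropropan-1-ol, i-PrMgCl, then Mg, THF) adds to 5 to give racemic 1-(8-methoxy-4-{[tri(propan-2-yl)silyl]oxy}naphthalen-1-yl)butane-1,4-diol F9. TEMPO (cat.) and PhI(OAc)2 in CH2Cl2 then oxidise the primary alcohol and the resulting lactol to lactone 10.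

**Further compounds**

F1 | step 8 | racemic 7,8-bis(benzyloxy)-4-(8-methoxy-4-{[tri(propan-2-yl)silyl]oxy}naphthalen-1-yl)-3,4-dihydronaphthalen-1(2H)-one | COc1cccc2c(O[Si](C(C)C)(C(C)C)C(C)C)ccc(C3CCC(=O)c4c3ccc(OCc5ccccc5)c4OCc6ccccc6)c12
F2 | step 8 | racemic 7,8-bis(benzyloxy)-4-(4-hydroxy-8-methoxynaphthalen-1-yl)-3,4-dihydronaphthalen-1(2H)-one | COc1cccc2c(O)ccc(C3CCC(=O)c4c3ccc(OCc5ccccc5)c4OCc6ccccc6)c12
F3 | step 8 | (4R)-7,8-bis(benzyloxy)-4-(4-hydroxy-8-methoxynaphthalen-1-yl)-3,4-dihydronaphthalen-1(2H)-one | COc1cccc2c(O)ccc([C@H]3CCC(=O)c4c3ccc(OCc5ccccc5)c4OCc6ccccc6)c12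
F4 | step 2 | 5-methoxynaphthalen-1-ol | COc1cccc2c(O)cccc12
F5 | step 2 | 4-bromo-5-methoxynaphthalen-1-ol | COc1cccc2c(O)ccc(Br)c12
F6 | step 2 | [(4-bromo-5-methoxynaphthalen-1-yl)oxy]tri(propan-2-yl)silane | COc1cccc2c(O[Si](C(C)C)(C(C)C)C(C)C)ccc(Br)c12
F7 | step 2 | (8-methoxy-4-{[tri(propan-2-yl)silyl]oxy}naphthalen-1-yl)lithium | COc1cccc2c(O[Si](C(C)C)(C(C)C)C(C)C)ccc([Li])c12
F8 | step 4 | chloromagnesium 3-(chloromagnesio)propan-1-olate | Cl[Mg]CCCO[Mg]Cl
F9 | step 4 | racemic 1-(8-methoxy-4-{[tri(propan-2-yl)silyl]oxy}naphthalen-1-yl)butane-1,4-diol | OCCCC(O)c1ccc(O[Si](C(C)C)(C(C)C)C(C)C)c2cccc(OC)c12
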